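**Plan**

- Retrosynthetic cuts: first the sulfate O–S bond and the phenol protecting groups; then ring B through its C1–C2 and C3–C4 bonds (the C1–C6 bond is re-formed in the same operation), back to a 3-alkylcyclobut-2-enone and (triisopropylsilyloxy)acetylene; then the ester C–O bond at the carbinol carbon of the ring B chain; last the aryl–CH2 bond of ring A.
- Forward order: ring A is bought as 2,4,6-trihydroxybenzaldehyde and receives the acetoxyundecyl chain by B-alkyl Suzuki coupling. Oxidation to the acid and Mitsunobu esterification with a terminal alkynol join the two chains. The alkyne is turned into a cyclobutenone, and ring B is grown on it last.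
- Enabling feature: ring B is a benzene ring with oxygen on C1 and C3 and the alkyl chain on C5. In the benzannulation the C1 oxygen is the cyclobutenone carbonyl (it emerges as free OH) and the C3 oxygen is that of the ynol ether (it emerges silylated). The two constitutionally equivalent oxygens are therefore formed already different, and only the free one is sulfated.
- Stereochemistry: both (S) carbinol centres come from 2-propyloxirane. The (S)-epoxide gives the acetate centre with retention; the (R)-epoxide gives the benzoate centre after Mitsunobu inversion. No C–C bond-forming step creates or touches a stereocentre.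

Key step: step 14

Assumption: both enantiomers of 2-propyloxirane are taken as commercial (each is the epoxide recovered from hydrolytic kinetic resolution of racemic 1,2-epoxypentane), and the aryl sulfate is carried as its potassium salt and protonated only in the last work-up.

**Route**

Step 1
Reactants: 1 (S)-2-propyloxirane; 2 6-bromohex-1-ene
Product: 4 (S)-undec-10-en-4-ol, via hex-5-enylmagnesium bromide 3 (not isolated)
Conditions: 2, Mg, THF, rt; then CuI (10 mol%), 1, THF, −30 to 0 °C
Reagents that add atoms: none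
Why: Copper-catalysed Grignard opening of a terminal epoxide occurs at the unsubstituted carbon, so the C–O bond of the stereocentre is untouched and the (S) configuration of 1 is carried into 4.

Step 2
Reactants: 4 (S)-undec-10-en-4-ol
Product: 5 (S)-undec-10-en-4-yl acetate
Conditions: Ac2O, pyridine, DMAP (cat.), CH2Cl2, rt
Reagents that add atoms: acetic anhydride, CC(=O)OC(C)=O
Why: DMAP-catalysed O-acylation of a secondary alcohol leaves the carbinol C–O bond intact, so the acetate stereocentre of the target is fixed here with retention.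

Step 3
Reactants: 6 2,4,6-trihydroxybenzaldehyde
Product: 7 2,4-bis(benzyloxy)-6-hydroxybenzaldehyde
Conditions: BnBr (2.1 equiv), K2CO3, DMF, rt
Reagents that add atoms: benzyl bromide, BrCc1ccccc1
Why: Williamson etherification is expected to stop after two benzylations because the remaining ortho hydroxyl is locked in a hydrogen bond to the formyl oxygen and is far less nucleophilic than the other two.

Step 4
Reactants: 7 2,4-bis(benzyloxy)-6-hydroxybenzaldehyde
Product: 8 3,5-bis(benzyloxy)-2-formylphenyl trifluoromethanesulfonate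
Conditions: Tf2O, pyridine, CH2Cl2, 0 °C
Reagents that add atoms: trifluoromethanesulfonic anhydride, O=S(=O)(OS(=O)(=O)C(F)(F)F)C(F)(F)F
Why: O-Triflation of the hydrogen-bonded phenol with triflic anhydride and pyridine is a routine sulfonylation and gives an aryl triflate that the ortho formyl group activates for oxidative addition.

Step 5
Reactants: 5 (S)-undec-10-en-4-yl acetate; 8 3,5-bis(benzyloxy)-2-formylphenyl trifluoromethanesulfonate
Product: 10 (S)-11-[3,5-bis(benzyloxy)-2-formylphenyl]undecan-4-yl acetate, via B-alkyl-9-BBN borane 9 (not isolated)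
Conditions: 5 (slight excess), 9-BBN, THF, 0 °C to rt; then 8, Pd(dppf)Cl2 (5 mol%), K3PO4 (aq), THF/DMF, 60 °C
Reagents that add atoms: none
Why: Anti-Markovnikov hydroboration of the terminal alkene followed by B-alkyl Suzuki–Miyaura coupling with the aryl triflate joins the chain to ring A under phosphate conditions that the acetate and the aldehyde tolerate, the alkene being kept in slight excess so that no B–H bond is left to reduce the aldehyde.

Step 6
Reactants: 10 (S)-11-[3,5-bis(benzyloxy)-2-formylphenyl]undecan-4-yl acetate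
Product: 11 2-[(8S)-8-acetoxyundecyl]-4,6-bis(benzyloxy)benzoic acid
Conditions: NaClO2, NaH2PO4, 2-methyl-2-butene, t-BuOH/THF/H2O, 0 °C to rt
Reagents that add atoms: sodium chlorite, [Na+].[O-]Cl=O
Why: Pinnick oxidation converts the hindered aryl aldehyde into the acid without touching the acetate, and the alkene scavenger removes the hypochlorous acid that would otherwise chlorinate the electron-rich ring.

Step 7
Reactants: 12 (R)-2-propyloxirane; 13 1-octyne
Product: 15 (R)-tridec-6-yn-4-ol, via oct-1-ynyllithium 14 (not isolated)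
Conditions: 13, n-BuLi, THF, −78 °C; BF3·OEt2; then 12, −78 °C
Reagents that add atoms: none
Why: BF3-promoted opening of a terminal epoxide by a lithium acetylide occurs only at the CH2 carbon, so the stereocentre of 12 is preserved in the (R)-homopropargylic alcohol.

Step 8
Reactants: 15 (R)-tridec-6-yn-4-ol
Product: 16 (R)-tridec-12-yn-4-ol
Conditions: KH, H2N(CH2)3NH2, 0 °C to rt; then H2O
Reagents that add atoms: none
Why: The alkyne zipper reaction moves the triple bond through propargyl–allenyl equilibria to the chain end, where it is trapped as the acetylide, and it cannot pass or epimerise the carbinol carbon, which is held as its alkoxide.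

Step 9
Reactants: 11 2-[(8S)-8-acetoxyundecyl]-4,6-bis(benzyloxy)benzoic acid; 16 (R)-tridec-12-yn-4-ol
Product: 17 (4S)-tridec-12-yn-4-yl 2-[(8S)-8-acetoxyundecyl]-4,6-bis(benzyloxy)benzoate
Conditions: PPh3, DIAD, THF, 0 °C to rt
Reagents that add atoms: none
Why: Mitsunobu esterification makes the carboxylate of the 2,6-disubstituted acid the nucleophile at the activated carbinol carbon, which avoids acyl substitution at the hindered carbonyl and sets the benzoate stereocentre as (S) by SN2 inversion of the (R)-alcohol.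

Step 10
Reactants: 17 (4S)-tridec-12-yn-4-yl 2-[(8S)-8-acetoxyundecyl]-4,6-bis(benzyloxy)benzoate
Product: 18 (4S)-11-(4,4-dichloro-3-oxocyclobut-1-en-1-yl)undecan-4-yl 2-[(8S)-8-acetoxyundecyl]-4,6-bis(benzyloxy)benzoate
Conditions: Cl3CCOCl, Zn–Cu couple, Et2O/DME, rt
Reagents that add atoms: trichloroacetyl chloride, ClC(=O)C(Cl)(Cl)Cl
Why: Dichloroketene generated in situ adds to the terminal alkyne in a regioselective (2+2) cycloaddition (carbonyl carbon to the unsubstituted alkyne carbon), while the esters and benzyl ethers are inert to this electrophile and DME ties up the ZnCl2 formed.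

Step 11
Reactants: 18 (4S)-11-(4,4-dichloro-3-oxocyclobut-1-en-1-yl)undecan-4-yl 2-[(8S)-8-acetoxyundecyl]-4,6-bis(benzyloxy)benzoate
Product: 19 (4S)-11-(3-oxocyclobut-1-en-1-yl)undecan-4-yl 2-[(8S)-8-acetoxyundecyl]-4,6-bis(benzyloxy)benzoate
Conditions: Zn dust, TMEDA, AcOH, EtOH, 0 °C to rt
Reagents that add atoms: none
Why: Buffered zinc reduction removes both alpha chlorine atoms of the 4,4-dichlorocyclobutenone by way of zinc enolates without reducing the strained enone, which is the standard route to 3-alkylcyclobutenones.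

Step 12
Reactants: 20 (trimethylsilyl)acetylene
Product: 23 triisopropyl{[(trimethylsilyl)ethynyl]oxy}silane, via lithium (trimethylsilyl)acetylide 21 (not isolated), via lithium 2-(trimethylsilyl)ethynolate 22 (not isolated)
Conditions: n-BuLi, THF, −78 °C; t-BuOOLi (from t-BuOOH and LiN(SiMe3)2), −78 to 0 °C; TIPSOTf, −78 to 0 °C
Reagents that add atoms: tert-butyl hydroperoxide, CC(C)(C)OO; triisopropylsilyl trifluoromethanesulfonate, CC(C)[Si](OS(=O)(=O)C(F)(F)F)(C(C)C)C(C)C
Why: The lithium acetylide attacks the electrophilic oxygen of lithium tert-butyl peroxide to give the ynolate, which the hard and bulky silyl triflate captures on oxygen to give a silyl ynol ether (oxenoid oxidation of an acetylide followed by O-silylation of the ynolate).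

Step 13
Reactants: 23 triisopropyl{[(trimethylsilyl)ethynyl]oxy}silane
Product: 24 (triisopropylsilyloxy)acetylene [(ethynyloxy)triisopropylsilane]
Conditions: K2CO3 (cat.), MeOH, 0 °C
Reagents that add atoms: none
Why: Base-catalysed methanolysis of the C(sp)–SiMe3 bond (protodesilylation of an alkynylsilane) is fast at 0 °C, whereas attack at the hindered oxygen-bound Si(i-Pr)3 group is slow, so the parent ynol ether should be released and is isolated by careful distillation.

Step 14
Reactants: 19 (4S)-11-(3-oxocyclobut-1-en-1-yl)undecan-4-yl 2-[(8S)-8-acetoxyundecyl]-4,6-bis(benzyloxy)benzoate; 24 (triisopropylsilyloxy)acetylene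
Product: 28 (4S)-11-[3-hydroxy-5-(triisopropylsilyloxy)phenyl]undecan-4-yl 2-[(8S)-8-acetoxyundecyl]-4,6-bis(benzyloxy)benzoate, via vinylketene 25 (not isolated), via 4-vinylcyclobutenone 26 (not isolated), via dienylketene 27 (not isolated)
Conditions: 24 (3 equiv), toluene, 80 to 110 °C, sealed tube
Reagents that add atoms: none
Why: Danheiser benzannulation: thermal 4π electrocyclic opening of cyclobutenone 19 gives vinylketene 25, whose ketene C=C bond adds the ynol ether in a (2+2) cycloaddition to give 26, and 4π opening of 26 gives dienylketene 27. Ring B is closed by thermal 6π electrocyclisation of 27 (bond between the ketene carbon and the terminal CH2 carbon), and the cyclohexadienone formed tautomerises to the phenol. The closest known reactions are the annulations of 3-alkylcyclobutenones with alkoxy- and trialkylsilyloxyalkynes, which give 5-alkylresorcinol monoethers. No stereocentre is created, and the neutral thermal conditions leave the two esters, the benzyl ethers and both carbinol centres untouched. The selectivity needed is the regiochemistry of the (2+2) step, and it is secured by the polarisation of the ynol ether: its unsubstituted, nucleophilic carbon bonds to the electrophilic ketene carbonyl carbon, so the former carbonyl oxygen becomes the free hydroxyl at C1, the silyloxy group sits at C3 and the chain at C5. An excess of 24 is used so that 25 is captured by the alkyne and not by the phenol already formed.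

Step 15
Reactants: 28 (4S)-11-[3-hydroxy-5-(triisopropylsilyloxy)phenyl]undecan-4-yl 2-[(8S)-8-acetoxyundecyl]-4,6-bis(benzyloxy)benzoate
Product: 29 potassium 3-[(8S)-8-({2-[(8S)-8-acetoxyundecyl]-4,6-bis(benzyloxy)benzoyl}oxy)undecyl]-5-(triisopropylsilyloxy)phenyl sulfate
Conditions: SO3·pyridine, pyridine, 40 °C; then aq. KHCO3
Reagents that add atoms: sulfur trioxide–pyridine complex, [O-]S(=O)(=O)[n+]1ccccc1; potassium hydrogen carbonate, [K+].OC(=O)[O-]
Why: O-Sulfation of a phenol with the SO3·pyridine complex is site-selective here because the phenol set free in step 14 is the only hydroxyl group in the molecule.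

Step 16
Reactants: 29 potassium 3-[(8S)-8-({2-[(8S)-8-acetoxyundecyl]-4,6-bis(benzyloxy)benzoyl}oxy)undecyl]-5-(triisopropylsilyloxy)phenyl sulfate
Product: 30 potassium 3-[(8S)-8-({2-[(8S)-8-acetoxyundecyl]-4,6-bis(benzyloxy)benzoyl}oxy)undecyl]-5-hydroxyphenyl sulfate
Conditions: KHF2, MeOH/THF, rt
Reagents that add atoms: none
Why: Bifluoride in methanol cleaves phenolic silyl ethers by attack of fluoride at silicon with the phenoxide as leaving group, under near-neutral conditions that should not disturb the acetate, the benzoate, the benzyl ethers or the aryl sulfate.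

Step 17
Reactants: 30 potassium 3-[(8S)-8-({2-[(8S)-8-acetoxyundecyl]-4,6-bis(benzyloxy)benzoyl}oxy)undecyl]-5-hydroxyphenyl sulfate
Product: 32 integracin D, via integracin D potassium salt 31 (not isolated)
Conditions: H2 (1 atm), Pd/C, MeOH/EtOAc, rt; filter; then cold 0.5 M HCl, EtOAc/n-BuOH extraction
Reagents that add atoms: none
Why: Hydrogenolysis over palladium on carbon removes the two aryl benzyl ethers without affecting the aryl sulfate, the esters or the saturated chains, and brief cold acidification protonates the sulfate to give the target as drawn.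

**Compound list**

1 | (S)-2-propyloxirane | CCC[C@H]1CO1 | starting material
2 | 6-bromohex-1-ene | C=CCCCCBr | starting material
3 | hex-5-enylmagnesium bromide | C=CCCCC[Mg]Br | intermediate
4 | (S)-undec-10-en-4-ol | CCC[C@H](O)CCCCCC=C | intermediate
5 | (S)-undec-10-en-4-yl acetate | CCC[C@@H](CCCCCC=C)OC(C)=O | intermediate
6 | 2,4,6-trihydroxybenzaldehyde | O=Cc1c(O)cc(O)cc1O | starting material
7 | 2,4-bis(benzyloxy)-6-hydroxybenzaldehyde | O=Cc1c(O)cc(OCc2ccccc2)cc1OCc1ccccc1 | intermediate
8 | 3,5-bis(benzyloxy)-2-formylphenyl trifluoromethanesulfonate | O=Cc1c(OS(=O)(=O)C(F)(F)F)cc(OCc2ccccc2)cc1OCc1ccccc1 | intermediate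
9 | (S)-11-(9-borabicyclo[3.3.1]nonan-9-yl)undecan-4-yl acetate | CCC[C@@H](CCCCCCCB1C2CCCC1CCC2)OC(C)=O | intermediate
10 | (S)-11-[3,5-bis(benzyloxy)-2-formylphenyl]undecan-4-yl acetate | CCC[C@@H](CCCCCCCc1cc(OCc2ccccc2)cc(OCc2ccccc2)c1C=O)OC(C)=O | intermediate
11 | 2-[(8S)-8-acetoxyundecyl]-4,6-bis(benzyloxy)benzoic acid | CCC[C@@H](CCCCCCCc1cc(OCc2ccccc2)cc(OCc2ccccc2)c1C(=O)O)OC(C)=O | intermediate
12 | (R)-2-propyloxirane | CCC[C@@H]1CO1 | starting material
13 | 1-octyne | CCCCCCC#C | starting material
14 | oct-1-ynyllithium | CCCCCCC#C[Li] | intermediate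
15 | (R)-tridec-6-yn-4-ol | CCC[C@@H](O)CC#CCCCCCC | intermediate
16 | (R)-tridec-12-yn-4-ol | CCC[C@@H](O)CCCCCCCC#C | intermediate
17 | (4S)-tridec-12-yn-4-yl 2-[(8S)-8-acetoxyundecyl]-4,6-bis(benzyloxy)benzoate | CCC[C@@H](CCCCCCCc1cc(OCc2ccccc2)cc(OCc2ccccc2)c1C(=O)O[C@@H](CCC)CCCCCCCC#C)OC(C)=O | intermediate
18 | (4S)-11-(4,4-dichloro-3-oxocyclobut-1-en-1-yl)undecan-4-yl 2-[(8S)-8-acetoxyundecyl]-4,6-bis(benzyloxy)benzoate | CCC[C@@H](CCCCCCCc1cc(OCc2ccccc2)cc(OCc2ccccc2)c1C(=O)O[C@@H](CCC)CCCCCCCC1=CC(=O)C1(Cl)Cl)OC(C)=O | intermediate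
19 | (4S)-11-(3-oxocyclobut-1-en-1-yl)undecan-4-yl 2-[(8S)-8-acetoxyundecyl]-4,6-bis(benzyloxy)benzoate | CCC[C@@H](CCCCCCCc1cc(OCc2ccccc2)cc(OCc2ccccc2)c1C(=O)O[C@@H](CCC)CCCCCCCC1=CC(=O)C1)OC(C)=O | intermediate
20 | (trimethylsilyl)acetylene | C#C[Si](C)(C)C | starting material
21 | lithium (trimethylsilyl)acetylide | [Li]C#C[Si](C)(C)C | intermediate
22 | lithium 2-(trimethylsilyl)ethynolate | [Li]OC#C[Si](C)(C)C | intermediate
23 | triisopropyl{[(trimethylsilyl)ethynyl]oxy}silane | C[Si](C)(C)C#CO[Si](C(C)C)(C(C)C)C(C)C | intermediate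
24 | (triisopropylsilyloxy)acetylene [(ethynyloxy)triisopropylsilane] | C#CO[Si](C(C)C)(C(C)C)C(C)C | intermediate
25 | vinylketene: (4S)-12-methylidene-14-oxotetradec-13-en-4-yl 2-[(8S)-8-acetoxyundecyl]-4,6-bis(benzyloxy)benzoate | CCC[C@@H](CCCCCCCc1cc(OCc2ccccc2)cc(OCc2ccccc2)c1C(=O)O[C@@H](CCC)CCCCCCCC(=C)C=C=O)OC(C)=O | intermediate
26 | 4-vinylcyclobutenone: (4S)-12-[4-oxo-2-(triisopropylsilyloxy)cyclobut-2-en-1-yl]tridec-12-en-4-yl 2-[(8S)-8-acetoxyundecyl]-4,6-bis(benzyloxy)benzoate (both epimers at the ring CH carbon) | CCC[C@@H](CCCCCCCc1cc(OCc2ccccc2)cc(OCc2ccccc2)c1C(=O)O[C@@H](CCC)CCCCCCCC(=C)C1C(=O)C=C1O[Si](C(C)C)(C(C)C)C(C)C)OC(C)=O | intermediate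
27 | dienylketene: (4S)-12-methylidene-16-oxo-14-(triisopropylsilyloxy)hexadeca-13,15-dien-4-yl 2-[(8S)-8-acetoxyundecyl]-4,6-bis(benzyloxy)benzoate (ketene and alkenyl group cis on the central double bond) | CCC[C@@H](CCCCCCCc1cc(OCc2ccccc2)cc(OCc2ccccc2)c1C(=O)O[C@@H](CCC)CCCCCCCC(=C)/C=C(O[Si](C(C)C)(C(C)C)C(C)C)\C=C=O)OC(C)=O | intermediate
28 | (4S)-11-[3-hydroxy-5-(triisopropylsilyloxy)phenyl]undecan-4-yl 2-[(8S)-8-acetoxyundecyl]-4,6-bis(benzyloxy)benzoate | CCC[C@@H](CCCCCCCc1cc(OCc2ccccc2)cc(OCc2ccccc2)c1C(=O)O[C@@H](CCC)CCCCCCCc1cc(O)cc(O[Si](C(C)C)(C(C)C)C(C)C)c1)OC(C)=O | intermediate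
29 | potassium 3-[(8S)-8-({2-[(8S)-8-acetoxyundecyl]-4,6-bis(benzyloxy)benzoyl}oxy)undecyl]-5-(triisopropylsilyloxy)phenyl sulfate | CCC[C@@H](CCCCCCCc1cc(OCc2ccccc2)cc(OCc2ccccc2)c1C(=O)O[C@@H](CCC)CCCCCCCc1cc(OS(=O)(=O)[O-])cc(O[Si](C(C)C)(C(C)C)C(C)C)c1)OC(C)=O.[K+] | intermediate
30 | potassium 3-[(8S)-8-({2-[(8S)-8-acetoxyundecyl]-4,6-bis(benzyloxy)benzoyl}oxy)undecyl]-5-hydroxyphenyl sulfate | CCC[C@@H](CCCCCCCc1cc(OCc2ccccc2)cc(OCc2ccccc2)c1C(=O)O[C@@H](CCC)CCCCCCCc1cc(O)cc(OS(=O)(=O)[O-])c1)OC(C)=O.[K+] | intermediate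
31 | integracin D potassium salt: potassium 3-[(8S)-8-({2-[(8S)-8-acetoxyundecyl]-4,6-dihydroxybenzoyl}oxy)undecyl]-5-hydroxyphenyl sulfate | CCC[C@@H](CCCCCCCc1cc(O)cc(O)c1C(=O)O[C@@H](CCC)CCCCCCCc1cc(O)cc(OS(=O)(=O)[O-])c1)OC(C)=O.[K+] | intermediate
32 | integracin D: 3-[(8S)-8-({2-[(8S)-8-acetoxyundecyl]-4,6-dihydroxybenzoyl}oxy)undecyl]-5-hydroxyphenyl hydrogen sulfate | CCC[C@@H](CCCCCCCc1cc(O)cc(O)c1C(=O)O[C@@H](CCC)CCCCCCCc1cc(O)cc(OS(=O)(=O)O)c1)OC(C)=O | target

**Step count and risks**

Total steps: 17. Longest linear sequence: 11 steps (steps 3, 4, 5, 6, 9, 10, 11, 14, 15, 16, 17).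

Steps most likely to fail:

1. Step 14 (benzannulation). Vinylketene 25 may be captured by the phenol already formed, giving aryl esters that cannot be saponified next to the two esters of the molecule. The ketene may also dimerise if the (2+2) step with the unsubstituted ynol ether is slow, and 24 may isomerise to the silylketene at the reaction temperature. Fallback: ring B is bought and attached by cross-coupling. Setting out from acid 11, epoxide 12 is opened with Grignard reagent 3 (CuI) to give (R)-undec-10-en-4-ol F1. Mitsunobu esterification of F1 with 11 (inversion) gives (4S)-undec-10-en-4-yl 2-[(8S)-8-acetoxyundecyl]-4,6-bis(benzyloxy)benzoate F2. Commercial 5-bromoresorcinol is monosilylated (TIPSCl, imidazole) to 3-bromo-5-(triisopropylsilyloxy)phenol F3. Hydroboration of F2 with 9-BBN gives (4S)-11-(9-borabicyclo[3.3.1]nonan-9-yl)undecan-4-yl 2-[(8S)-8-acetoxyundecyl]-4,6-bis(benzyloxy)benzoate F4, and B-alkyl Suzuki–Miyaura coupling of F4 with F3 (Pd(dppf)Cl2, K3PO4) should deliver 28, where the route is rejoined.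

2. Step 13 (C-desilylation of the ynol ether). Cleavage of the O–Si bond or addition of methanol to the ynol ether may compete with desilylation at carbon, and volatile 24 may be lost on isolation. Fallback: the C–Si bond is carried through the annulation and cleaved from the arene. Setting out from 19 and 23, heating as in step 14 should give (4S)-11-[3-hydroxy-5-(triisopropylsilyloxy)-4-(trimethylsilyl)phenyl]undecan-4-yl 2-[(8S)-8-acetoxyundecyl]-4,6-bis(benzyloxy)benzoate F5. The silyl-bearing alkyne carbon remains the nucleophilic one, so the regiochemistry is unchanged. Ipso-protodesilylation of this electron-rich arylsilane with CF3CO2H in CH2Cl2 at 0 °C returns to 28.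

3. Step 5 (B-alkyl Suzuki coupling next to a free aldehyde). Hydride transfer from the alkylborane to the formyl group, or base-induced cleavage of the activated triflate before transmetalation, may erode the coupling. Fallback: the coupling is moved to the carboxylic acid oxidation level. Setting out from 8, Pinnick oxidation gives 2,4-bis(benzyloxy)-6-(trifluoromethylsulfonyloxy)benzoic acid F6. Mitsunobu esterification with 2-(trimethylsilyl)ethanol gives 2-(trimethylsilyl)ethyl 2,4-bis(benzyloxy)-6-(trifluoromethylsulfonyloxy)benzoate F7. B-alkyl Suzuki–Miyaura coupling of F7 with borane 9 gives 2-(trimethylsilyl)ethyl 2-[(8S)-8-acetoxyundecyl]-4,6-bis(benzyloxy)benzoate F8. Fluoride (Bu4NF, AcOH, THF) then cleaves the silylethyl ester without touching the acetate and returns to 11.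

Further compounds
F1 | step 14 | (R)-undec-10-en-4-ol | CCC[C@@H](O)CCCCCC=C
F2 | step 14 | (4S)-undec-10-en-4-yl 2-[(8S)-8-acetoxyundecyl]-4,6-bis(benzyloxy)benzoate | CCC[C@@H](CCCCCCCc1cc(OCc2ccccc2)cc(OCc2ccccc2)c1C(=O)O[C@@H](CCC)CCCCCC=C)OC(C)=O
F3 | step 14 | 3-bromo-5-(triisopropylsilyloxy)phenol | Oc1cc(Br)cc(O[Si](C(C)C)(C(C)C)C(C)C)c1
F4 | step 14 | (4S)-11-(9-borabicyclo[3.3.1]nonan-9-yl)undecan-4-yl 2-[(8S)-8-acetoxyundecyl]-4,6-bis(benzyloxy)benzoate | CCC[C@@H](CCCCCCCc1cc(OCc2ccccc2)cc(OCc2ccccc2)c1C(=O)O[C@@H](CCC)CCCCCCCB1C2CCCC1CCC2)OC(C)=O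
F5 | step 13 | (4S)-11-[3-hydroxy-5-(triisopropylsilyloxy)-4-(trimethylsilyl)phenyl]undecan-4-yl 2-[(8S)-8-acetoxyundecyl]-4,6-bis(benzyloxy)benzoate | CCC[C@@H](CCCCCCCc1cc(OCc2ccccc2)cc(OCc2ccccc2)c1C(=O)O[C@@H](CCC)CCCCCCCc1cc(O)c([Si](C)(C)C)c(O[Si](C(C)C)(C(C)C)C(C)C)c1)OC(C)=O
F6 | step 5 | 2,4-bis(benzyloxy)-6-(trifluoromethylsulfonyloxy)benzoic acid | OC(=O)c1c(OS(=O)(=O)C(F)(F)F)cc(OCc2ccccc2)cc1OCc1ccccc1
F7 | step 5 | 2-(trimethylsilyl)ethyl 2,4-bis(benzyloxy)-6-(trifluoromethylsulfonyloxy)benzoate | C[Si](C)(C)CCOC(=O)c1c(OS(=O)(=O)C(F)(F)F)cc(OCc2ccccc2)cc1OCc1ccccc1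
F8 | step 5 | 2-(trimethylsilyl)ethyl 2-[(8S)-8-acetoxyundecyl]-4,6-bis(benzyloxy)benzoate | CCC[C@@H](CCCCCCCc1cc(OCc2ccccc2)cc(OCc2ccccc2)c1C(=O)OCC[Si](C)(C)C)OC(C)=O
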